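**Retrosynthetic overview**

1. The target arecatannin a2 (13) comes from the fully protected tetramer 11 by removal of four O-TBS and sixteen O-benzyl groups.
2. Each C4–C8 interflavan bond is cut with inverted polarity. C8 of the lower unit becomes an aryl cation equivalent (aryl bromide, then ArPdBr). C4 of the incoming unit becomes a benzylcopper carbanion equivalent, made by CuH addition to the 3,4-silyl enol ether 4 of a flavan-3-one. The enol ether β-carbon and the phloroglucinol CH are both donors by nature.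
3. The same step puts H on C3 and the aryl group on C4 from the face away from the 2-aryl group, so the 2,3-cis-3,4-trans (epicatechin-4β) pattern is set in one operation.
4. Assembly is bottom-up: catechin unit 6 → dimer 7 → trimer 9 → tetramer 11. Each round is C8 bromination of the top unit, then coupling with the common monomer 4.
5. No ring is built. All rings come intact from (+)-catechin, the only carbon-skeleton starting material; the units are attached in the order bottom, third, second, top.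

Assumption: species that exist only on the catalysts (metal hydride, organocopper and organopalladium intermediates) are described in the Why lines and are not numbered as compounds.
Abbreviations: Bn = benzyl, TBS = tert-butyldimethylsilyl, TMS = trimethylsilyl, "top unit" = the unit whose C8 is still free.

**Route**

Step 1
Reactants: 1 (+)-catechin
Product: 2 5,7,3',4'-tetra-O-benzyl-(+)-catechin
Conditions: BnBr (4.4 equiv), K2CO3, DMF, 0 °C → rt
Reagents that add atoms: benzyl bromide BrCc1ccccc1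
Why: Williamson etherification in which carbonate deprotonates only the four phenols, so the C3 alcohol stays free and neither stereocentre is touched.

Step 2
Reactants: 2 5,7,3',4'-tetra-O-benzyl-(+)-catechin
Product: 3 (2R)-5,7-bis(benzyloxy)-2-[3,4-bis(benzyloxy)phenyl]chroman-3-one
Conditions: Dess–Martin periodinane, CH2Cl2, rt
Reagents that add atoms: none
Why: Dess–Martin oxidation of the secondary alcohol under neutral, non-enolising conditions removes the C3 centre (rebuilt cis in the coupling) and leaves the 2R centre intact.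

Step 3
Reactants: 3 (2R)-5,7-bis(benzyloxy)-2-[3,4-bis(benzyloxy)phenyl]chroman-3-one
Product: 4 (2R)-3-(tert-butyldimethylsilyloxy)-5,7-bis(benzyloxy)-2-[3,4-bis(benzyloxy)phenyl]-2H-chromene
Conditions: TBSOTf (1.3 equiv), Et3N, CH2Cl2, −78 → −20 °C
Reagents that add atoms: tert-butyldimethylsilyl triflate CC(C)(C)[Si](C)(C)OS(=O)(=O)C(F)(F)F
Why: Soft enolisation (silyl triflate/amine) removes one of the two unhindered benzylic C4 protons rather than the tertiary C2 proton, as 2-tetralones enolise toward the benzylic carbon, giving the conjugated 2H-chromene silyl enol ether with the 2R centre untouched.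

Step 4
Reactants: 2 5,7,3',4'-tetra-O-benzyl-(+)-catechin
Product: 6 8-bromo-3-O-TBS-5,7,3',4'-tetra-O-benzyl-(+)-catechin, via 8-bromo alcohol 5 (not isolated)
Conditions: NBS (1.0 equiv), CH2Cl2, −78 → 0 °C; then 2,6-lutidine, TBSOTf, 0 °C
Reagents that add atoms: N-bromosuccinimide O=C1CCC(=O)N1Br; tert-butyldimethylsilyl triflate CC(C)(C)[Si](C)(C)OS(=O)(=O)C(F)(F)F
Why: Electrophilic aromatic bromination goes to C8 of ring A (ortho to O1, para to the 5-benzyloxy group and less hindered than C6 between two benzyloxy groups), and the free alcohol is then silylated in the same flask without touching a stereocentre.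

Step 5
Reactants: 4 (2R)-3-(tert-butyldimethylsilyloxy)-5,7-bis(benzyloxy)-2-[3,4-bis(benzyloxy)phenyl]-2H-chromene (1.5 equiv); 6 8-bromo-3-O-TBS-5,7,3',4'-tetra-O-benzyl-(+)-catechin
Product: 7 protected dimer [3-O-TBS-tetra-O-benzyl-epicatechin]-(4β→8)-[3-O-TBS-tetra-O-benzyl-catechin]
Conditions: Cu(OAc)2/(±)-DTBM-SEGPHOS (10 mol %), Pd(OAc)2/RuPhos (5 mol %), MeSiH(OMe)2 (slow addition), NaOSiMe3, toluene, 45 °C
Reagents that add atoms: none
Why: Proposed new method: ligated CuH (monovalent copper) adds syn across the C3=C4 enol ether bond of 4 from the β face opposite the pseudoaxial 2-aryl group, putting H on C3 (this sets the 2,3-cis C3 centre) and copper on benzylic C4, and this β-silyloxy benzylcopper (C4 as a carbanion equivalent, the reverse of its usual cationic role) transmetallates with retention, because the α face is blocked by the axial 3-OTBS and the 2-aryl group and a syn β-silyloxy elimination is geometrically impossible, to the divalent palladium species ArPd(L)Br formed by oxidative addition of 6 (C8 as an aryl cation equivalent, the reverse of its usual nucleophilic role), so that reductive elimination sets the 4β, 3,4-trans centre; the closest known reaction type is the CuH/palladium dual-catalysed hydroarylation of vinylarenes with aryl bromides, with the syn-selective Cu/Pd arylboration of cyclic styrenes as the stereochemical analogy.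

Step 6
Reactants: 7 protected dimer
Product: 8 protected dimer brominated at C8 of the top unit
Conditions: NBS (1.05 equiv), CH2Cl2, −78 → −20 °C
Reagents that add atoms: N-bromosuccinimide O=C1CCC(=O)N1Br
Why: Electrophilic aromatic bromination in which only the top unit still has a free C8, while every remaining C6 lies between two benzyloxy groups and reacts more slowly.

Step 7
Reactants: 8 protected dimer bromide; 4 silyl enol ether (2 equiv)
Product: 9 protected trimer [epicatechin]-(4β→8)-[epicatechin]-(4β→8)-[catechin] (dodeca-O-benzyl tris-O-TBS)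
Conditions: Cu(OAc)2/(±)-DTBM-SEGPHOS (10 mol %), Pd(OAc)2/RuPhos (5 mol %), MeSiH(OMe)2 (slow addition), NaOSiMe3, toluene, 45 °C
Reagents that add atoms: none
Why: Proposed new method: the same CuH/palladium syn-hydroarylation as in step 5, in which β-face hydrocupration of 4 sets the new 2,3-cis C3 centre and retentive transfer of the C4 benzylcopper to the divalent palladium aryl from 8 sets the new 4β centre, the C8–Br bond being remote from the existing interflavan bond so that it behaves like that of 6; closest known reaction type: CuH/palladium dual-catalysed hydroarylation of vinylarenes with aryl bromides.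

Step 8
Reactants: 9 protected trimer
Product: 10 protected trimer brominated at C8 of the top unit
Conditions: NBS (1.05 equiv), CH2Cl2, −78 → −20 °C
Reagents that add atoms: N-bromosuccinimide O=C1CCC(=O)N1Br
Why: Electrophilic aromatic bromination at the only free C8, for the same steric and electronic reasons as in step 6.

Step 9
Reactants: 10 protected trimer bromide; 4 silyl enol ether (2 equiv)
Product: 11 protected tetramer (hexadeca-O-benzyl tetrakis-O-TBS arecatannin a2)
Conditions: Cu(OAc)2/(±)-DTBM-SEGPHOS (10 mol %), Pd(OAc)2/RuPhos (5 mol %), MeSiH(OMe)2 (slow addition), NaOSiMe3, toluene, 45 °C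
Reagents that add atoms: none
Why: Proposed new method: the same CuH/palladium syn-hydroarylation as in step 5, with H delivered to C3 and the trimer aryl group to C4 on the β face of 4 through a benzylcopper to divalent palladium aryl transfer with retention, which sets the 2,3-cis and 4β centres of the fourth unit; closest known reaction type: CuH/palladium dual-catalysed hydroarylation of vinylarenes with aryl bromides.

Step 10
Reactants: 11 protected tetramer
Product: 12 hexadeca-O-benzyl arecatannin a2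
Conditions: TBAF (6 equiv), THF, rt → 40 °C
Reagents that add atoms: none
Why: Fluoride-mediated desilylation, driven by Si–F bond formation, frees the four secondary alcohols without affecting benzyl ethers, interflavan bonds or stereocentres.

Step 11
Reactants: 12 hexadeca-O-benzyl arecatannin a2
Product: 13 arecatannin a2
Conditions: H2 (1 atm), Pd(OH)2/C, THF/MeOH/H2O, rt
Reagents that add atoms: none
Why: Catalytic hydrogenolysis cleaves all sixteen benzyl ethers under neutral conditions that leave the acid-sensitive interflavan bonds and every stereocentre unchanged.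

**Compound list**

1 | (+)-catechin, (2R,3S) | Oc1cc(O)c2c(c1)O[C@H](c1ccc(O)c(O)c1)[C@@H](O)C2 | starting material
2 | 5,7,3',4'-tetra-O-benzyl-(+)-catechin, (2R,3S) | C(c1ccccc1)Oc1cc(OCc3ccccc3)c2c(c1)O[C@H](c1ccc(OCc3ccccc3)c(OCc3ccccc3)c1)[C@@H](O)C2 | intermediate
3 | (2R)-5,7-bis(benzyloxy)-2-[3,4-bis(benzyloxy)phenyl]chroman-3-one | C(c1ccccc1)Oc1cc(OCc3ccccc3)c2c(c1)O[C@H](c1ccc(OCc3ccccc3)c(OCc3ccccc3)c1)C(=O)C2 | intermediate
4 | (2R)-3-(tert-butyldimethylsilyloxy)-5,7-bis(benzyloxy)-2-[3,4-bis(benzyloxy)phenyl]-2H-chromene | C(c1ccccc1)Oc1cc(OCc3ccccc3)c2c(c1)O[C@H](c1ccc(OCc3ccccc3)c(OCc3ccccc3)c1)C(O[Si](C)(C)C(C)(C)C)=C2 | intermediate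
5 | 8-bromo-5,7,3',4'-tetra-O-benzyl-(+)-catechin, (2R,3S) | Brc1c(OCc3ccccc3)cc(OCc3ccccc3)c2c1O[C@H](c1ccc(OCc3ccccc3)c(OCc3ccccc3)c1)[C@@H](O)C2 | intermediate
6 | 8-bromo-3-O-TBS-5,7,3',4'-tetra-O-benzyl-(+)-catechin, (2R,3S) | Brc1c(OCc3ccccc3)cc(OCc3ccccc3)c2c1O[C@H](c1ccc(OCc3ccccc3)c(OCc3ccccc3)c1)[C@@H](O[Si](C)(C)C(C)(C)C)C2 | intermediate
7 | protected dimer: 3-O-TBS-tetra-O-benzyl-epicatechin (2,3-cis, 3,4-trans) linked 4β→8 to 3-O-TBS-tetra-O-benzyl-catechin | C(c1ccccc1)Oc1cc(OCc3ccccc3)c2c(c1)O[C@H](c1ccc(OCc3ccccc3)c(OCc3ccccc3)c1)[C@H](O[Si](C)(C)C(C)(C)C)[C@H]2c1c(OCc3ccccc3)cc(OCc3ccccc3)c2c1O[C@H](c1ccc(OCc3ccccc3)c(OCc3ccccc3)c1)[C@@H](O[Si](C)(C)C(C)(C)C)C2 | intermediate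
8 | protected dimer 7 with bromine at C8 of the top (epicatechin) unit | Brc1c(OCc3ccccc3)cc(OCc3ccccc3)c2c1O[C@H](c1ccc(OCc3ccccc3)c(OCc3ccccc3)c1)[C@H](O[Si](C)(C)C(C)(C)C)[C@H]2c1c(OCc3ccccc3)cc(OCc3ccccc3)c2c1O[C@H](c1ccc(OCc3ccccc3)c(OCc3ccccc3)c1)[C@@H](O[Si](C)(C)C(C)(C)C)C2 | intermediate
9 | protected trimer: epicatechin-(4β→8)-epicatechin-(4β→8)-catechin, every phenol as benzyl ether, every 3-OH as TBS ether | C(c1ccccc1)Oc1cc(OCc3ccccc3)c2c(c1)O[C@H](c1ccc(OCc3ccccc3)c(OCc3ccccc3)c1)[C@H](O[Si](C)(C)C(C)(C)C)[C@H]2c1c(OCc3ccccc3)cc(OCc3ccccc3)c2c1O[C@H](c1ccc(OCc3ccccc3)c(OCc3ccccc3)c1)[C@H](O[Si](C)(C)C(C)(C)C)[C@H]2c1c(OCc3ccccc3)cc(OCc3ccccc3)c2c1O[C@H](c1ccc(OCc3ccccc3)c(OCc3ccccc3)c1)[C@@H](O[Si](C)(C)C(C)(C)C)C2 | intermediate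
10 | protected trimer 9 with bromine at C8 of the top unit | Brc1c(OCc3ccccc3)cc(OCc3ccccc3)c2c1O[C@H](c1ccc(OCc3ccccc3)c(OCc3ccccc3)c1)[C@H](O[Si](C)(C)C(C)(C)C)[C@H]2c1c(OCc3ccccc3)cc(OCc3ccccc3)c2c1O[C@H](c1ccc(OCc3ccccc3)c(OCc3ccccc3)c1)[C@H](O[Si](C)(C)C(C)(C)C)[C@H]2c1c(OCc3ccccc3)cc(OCc3ccccc3)c2c1O[C@H](c1ccc(OCc3ccccc3)c(OCc3ccccc3)c1)[C@@H](O[Si](C)(C)C(C)(C)C)C2 | intermediate
11 | protected tetramer: hexadeca-O-benzyl tetrakis(3-O-TBS) arecatannin a2 | C(c1ccccc1)Oc1cc(OCc3ccccc3)c2c(c1)O[C@H](c1ccc(OCc3ccccc3)c(OCc3ccccc3)c1)[C@H](O[Si](C)(C)C(C)(C)C)[C@H]2c1c(OCc3ccccc3)cc(OCc3ccccc3)c2c1O[C@H](c1ccc(OCc3ccccc3)c(OCc3ccccc3)c1)[C@H](O[Si](C)(C)C(C)(C)C)[C@H]2c1c(OCc3ccccc3)cc(OCc3ccccc3)c2c1O[C@H](c1ccc(OCc3ccccc3)c(OCc3ccccc3)c1)[C@H](O[Si](C)(C)C(C)(C)C)[C@H]2c1c(OCc3ccccc3)cc(OCc3ccccc3)c2c1O[C@H](c1ccc(OCc3ccccc3)c(OCc3ccccc3)c1)[C@@H](O[Si](C)(C)C(C)(C)C)C2 | intermediate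
12 | hexadeca-O-benzyl arecatannin a2 (four free 3-OH groups) | C(c1ccccc1)Oc1cc(OCc3ccccc3)c2c(c1)O[C@H](c1ccc(OCc3ccccc3)c(OCc3ccccc3)c1)[C@H](O)[C@H]2c1c(OCc3ccccc3)cc(OCc3ccccc3)c2c1O[C@H](c1ccc(OCc3ccccc3)c(OCc3ccccc3)c1)[C@H](O)[C@H]2c1c(OCc3ccccc3)cc(OCc3ccccc3)c2c1O[C@H](c1ccc(OCc3ccccc3)c(OCc3ccccc3)c1)[C@H](O)[C@H]2c1c(OCc3ccccc3)cc(OCc3ccccc3)c2c1O[C@H](c1ccc(OCc3ccccc3)c(OCc3ccccc3)c1)[C@@H](O)C2 | intermediate
13 | arecatannin a2, epicatechin-(4β→8)-epicatechin-(4β→8)-epicatechin-(4β→8)-catechin | Oc1cc(O)c2c(c1)O[C@H](c1ccc(O)c(O)c1)[C@H](O)[C@H]2c1c(O)cc(O)c2c1O[C@H](c1ccc(O)c(O)c1)[C@H](O)[C@H]2c1c(O)cc(O)c2c1O[C@H](c1ccc(O)c(O)c1)[C@H](O)[C@H]2c1c(O)cc(O)c2c1O[C@H](c1ccc(O)c(O)c1)[C@@H](O)C2 | target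

**Totals**

Total step count: 11.
Longest linear sequence: 10 steps (1 → 2 → 3 → 4 → 7 → 8 → 9 → 10 → 11 → 12 → 13).

**Steps most likely to fail, with fallbacks**

Step 5 (and its repeats, steps 7 and 9). The risks are slow hydrocupration of the hindered, electron-rich trisubstituted enol ether, anti loss of silanolate from the benzylcopper to give the 3-deoxy flav-3-ene, cleavage of the silyl enol ether by NaOSiMe3, hydrodebromination of the aryl bromide, and transmetallation with inversion, which would give the 4α epimer. The fallback sets out from compound 3 and comes back to the route at compound 7. Reduction of 3 with LiBH(s-Bu)3 (THF, −78 °C, hydride from the face opposite the 2-aryl group) gives 5,7,3',4'-tetra-O-benzyl-(−)-epicatechin F1. Silylation (TBSOTf, 2,6-lutidine, CH2Cl2, 0 °C) gives 3-O-TBS-5,7,3',4'-tetra-O-benzyl-(−)-epicatechin F2. Oxidation at C4 with DDQ in CH2Cl2/AcOH gives 4β-acetoxy-3-O-TBS-5,7,3',4'-tetra-O-benzyl-(−)-epicatechin F3. F3 and bromide 6 are then joined by a nickel-catalysed reductive cross-electrophile coupling (NiBr2(MeOCH2CH2OMe), 4,4'-di-tert-butyl-2,2'-bipyridine, Mn powder, DMA, rt). The C4 benzylic radical is captured by the aryl-nickel species trans to the 3-OTBS group, giving 7 with C3 already fixed by the hydride reduction. The same pair of electrophiles logic applies to bromides 8 and 10, which would give 9 and 11.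

Step 3. The risks are enolisation toward C2 (loss of the 2R centre) or a mixture of enol ether regioisomers. The fallback sets out from compound 2 and comes back to the route at compound 4. Silylation of the 3-OH (TBSOTf, 2,6-lutidine, CH2Cl2, 0 °C) gives 3-O-TBS-5,7,3',4'-tetra-O-benzyl-(+)-catechin F4. DDQ (1.05 equiv) with 2,6-di-tert-butylpyridine in CH2Cl2 at −20 °C abstracts hydride from C4 of F4, and the cation loses the axial, antiperiplanar H-3 to give enol ether 4. C2 is never next to a carbonyl group in this sequence.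

Step 6 (the same question arises at step 8). The risk is bromination at a C6 position of the oligomer instead of C8 of the top unit. The fallback sets out from compound 5 (isolated this time) and comes back to the route at compound 8; it fixes the site of bromination with a silicon placeholder carried in from the monomer. Treatment of 5 with n-BuLi (2.2 equiv, THF, −78 °C; alkoxide formation, then Br/Li exchange) and TMSCl gives 3-O-trimethylsilyl-8-(trimethylsilyl)-5,7,3',4'-tetra-O-benzyl-(+)-catechin F5. K2CO3/MeOH cleaves only the O–Si bond and gives 8-(trimethylsilyl)-5,7,3',4'-tetra-O-benzyl-(+)-catechin F6. Buffered Dess–Martin oxidation gives (2R)-8-(trimethylsilyl)-5,7-bis(benzyloxy)-2-[3,4-bis(benzyloxy)phenyl]chroman-3-one F7. TBSOTf/Et3N gives the 8-silylated TBS enol ether F8. Coupling of F8 with 6 under the step 5 conditions gives the 8-silylated protected dimer F9. NBS (CH2Cl2, −78 °C) then replaces silicon by bromine at the ipso carbon only and returns to the route at 8.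

**Further compounds**

F1 | step 5 | 5,7,3',4'-tetra-O-benzyl-(−)-epicatechin | C(c1ccccc1)Oc1cc(OCc3ccccc3)c2c(c1)O[C@H](c1ccc(OCc3ccccc3)c(OCc3ccccc3)c1)[C@H](O)C2
F2 | step 5 | 3-O-TBS-5,7,3',4'-tetra-O-benzyl-(−)-epicatechin | C(c1ccccc1)Oc1cc(OCc3ccccc3)c2c(c1)O[C@H](c1ccc(OCc3ccccc3)c(OCc3ccccc3)c1)[C@H](O[Si](C)(C)C(C)(C)C)C2
F3 | step 5 | 4β-acetoxy-3-O-TBS-5,7,3',4'-tetra-O-benzyl-(−)-epicatechin | C(c1ccccc1)Oc1cc(OCc3ccccc3)c2c(c1)O[C@H](c1ccc(OCc3ccccc3)c(OCc3ccccc3)c1)[C@H](O[Si](C)(C)C(C)(C)C)[C@H]2OC(C)=O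
F4 | step 3 | 3-O-TBS-5,7,3',4'-tetra-O-benzyl-(+)-catechin | C(c1ccccc1)Oc1cc(OCc3ccccc3)c2c(c1)O[C@H](c1ccc(OCc3ccccc3)c(OCc3ccccc3)c1)[C@@H](O[Si](C)(C)C(C)(C)C)C2
F5 | step 6 | 3-O-trimethylsilyl-8-(trimethylsilyl)-5,7,3',4'-tetra-O-benzyl-(+)-catechin | C[Si](C)(C)c1c(OCc3ccccc3)cc(OCc3ccccc3)c2c1O[C@H](c1ccc(OCc3ccccc3)c(OCc3ccccc3)c1)[C@@H](O[Si](C)(C)C)C2
F6 | step 6 | 8-(trimethylsilyl)-5,7,3',4'-tetra-O-benzyl-(+)-catechin | C[Si](C)(C)c1c(OCc3ccccc3)cc(OCc3ccccc3)c2c1O[C@H](c1ccc(OCc3ccccc3)c(OCc3ccccc3)c1)[C@@H](O)C2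
F7 | step 6 | (2R)-8-(trimethylsilyl)-5,7-bis(benzyloxy)-2-[3,4-bis(benzyloxy)phenyl]chroman-3-one | C[Si](C)(C)c1c(OCc3ccccc3)cc(OCc3ccccc3)c2c1O[C@H](c1ccc(OCc3ccccc3)c(OCc3ccccc3)c1)C(=O)C2
F8 | step 6 | (2R)-3-(tert-butyldimethylsilyloxy)-8-(trimethylsilyl)-5,7-bis(benzyloxy)-2-[3,4-bis(benzyloxy)phenyl]-2H-chromene | C[Si](C)(C)c1c(OCc3ccccc3)cc(OCc3ccccc3)c2c1O[C@H](c1ccc(OCc3ccccc3)c(OCc3ccccc3)c1)C(O[Si](C)(C)C(C)(C)C)=C2
F9 | step 6 | protected dimer 7 carrying a trimethylsilyl group at C8 of the top unit | C[Si](C)(C)c1c(OCc3ccccc3)cc(OCc3ccccc3)c2c1O[C@H](c1ccc(OCc3ccccc3)c(OCc3ccccc3)c1)[C@H](O[Si](C)(C)C(C)(C)C)[C@H]2c1c(OCc3ccccc3)cc(OCc3ccccc3)c2c1O[C@H](c1ccc(OCc3ccccc3)c(OCc3ccccc3)c1)[C@@H](O[Si](C)(C)C(C)(C)C)C2
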